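**Plan**

1. Carotenoid numbering is used, with primes for the dihydroxylated half and C1''–C3'' for the first three side-chain carbons. The first cuts are C7=C8 and C7'=C8' (two Wittig olefinations), which give the C20 dialdehyde crocetindial and two (cyclohexenylmethyl)phosphonium salts.
2. In each salt a 1,2-shift is undone: the C1–C6 bond is replaced by C1–C5, so C6 leaves the ring. The six-ring allyl cation C5–C6–C7 then becomes an α-(cyclopentyl)vinyl cation, that is, the enol triflate of a 1-acetyl-1,2,2-trimethylcyclopentane. Further cuts are C2''=C3'' (cross metathesis, primed half), C1''–C2'' (alkenyl cuprate + iodide) and C6–C7 (MeLi + lactone).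
3. Enabling feature: in the ring C1–C6, the run C5(CH3)–C1(CH3)2–C2(H)(C1'') that flanks C6 is the camphoric acid skeleton (1,2,2-trimethylcyclopentane-1,3-dicarboxylic acid) once C6 is exocyclic on C5. The tertiary CO2H carbon is C6 and the secondary CO2H carbon is C1''. C1 is the only fully substituted neighbour of C5, hence the carbon that migrates.
4. Forward: (−)-camphoric acid → lactone → methyl ketone → allyl ketone → enol triflate → side chain → five-to-six ring enlargement with PPh3 capture. The same sequence runs from (+)-camphoric acid with a prenyl side chain. Then unprimed salt + crocetindial, primed salt + the resulting C35 aldehyde, and deacetylation.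
5. Stereochemistry: the target as drawn is (2R,2'S). C2' is C3 of (1S,3R)-camphoric acid and C2 is C3 of (1R,3S)-camphoric acid; both are carried through untouched, while the quaternary camphoric centre is consumed. Seven E double bonds come with crocetindial; the two new ones come from the Wittig steps with Z→E equilibration.

Key step: step 8

Assumption: crocetindial (8,8'-diapocarotene-8,8'-dial), both enantiomers of camphoric acid and 2-methylidenepropane-1,3-diyl diacetate are taken as purchasable.

**Primed half, from (−)-camphoric acid**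

Step 1
Reactants: 1 (1S,3R)-(−)-camphoric acid
Product: 2 (1S,3R)-3-(methoxycarbonyl)-1,2,2-trimethylcyclopentane-1-carboxylic acid
Conditions: MeOH, H2SO4 (cat.), reflux
Reagents that add atoms: methanol, CO
Why: Fischer esterification should stop at the monoester because the tertiary carboxyl, wedged between a quaternary ring carbon and the gem-dimethyl carbon, cannot reach the tetrahedral intermediate, so only the secondary carboxyl (future C1'') reacts and no stereocentre is touched.

Step 2
Reactants: 2 (1S,3R)-3-(methoxycarbonyl)-1,2,2-trimethylcyclopentane-1-carboxylic acid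
Product: 4 (1S,5R)-1,8,8-trimethyl-3-oxabicyclo[3.2.1]octan-2-one, via hydroxy acid 3 (not isolated)
Conditions: LiBH4 (3 equiv), THF, 0 °C to reflux; then 2 M HCl, rt
Reagents that add atoms: none
Why: Chemoselective borohydride reduction of the ester beside the inert lithium carboxylate, then acid-induced lactonisation of the cis-1,3-hydroxy acid, differentiates the two carboxyl carbons in a temporary ring without touching either stereocentre.

Step 3
Reactants: 4 (1S,5R)-1,8,8-trimethyl-3-oxabicyclo[3.2.1]octan-2-one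
Product: 5 1-[(1S,3R)-3-(hydroxymethyl)-1,2,2-trimethylcyclopentyl]ethan-1-one
Conditions: MeLi (1.05 equiv), Et2O, −78 to −20 °C; then H2O
Reagents that add atoms: methyllithium, [Li]C
Why: 1,2-Addition of an organolithium to a non-enolisable, hindered lactone should stop at the lactolate and release the methyl ketone on quench, which brings in C7 and frees the primary alcohol on C1''.

Step 4
Reactants: 5 1-[(1S,3R)-3-(hydroxymethyl)-1,2,2-trimethylcyclopentyl]ethan-1-one
Product: 6 1-[(1S,3R)-3-(iodomethyl)-1,2,2-trimethylcyclopentyl]ethan-1-one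
Conditions: I2, PPh3, imidazole, CH2Cl2, 0 °C to rt
Reagents that add atoms: iodine, II
Why: Appel-type iodination converts the only primary hydroxyl into the iodide under nearly neutral conditions, and ring–chain tautomerism of 5 does no harm because only the open form is consumed.

Step 5
Reactants: 6 1-[(1S,3R)-3-(iodomethyl)-1,2,2-trimethylcyclopentyl]ethan-1-one
Product: 7 1-[(1S,3S)-1,2,2-trimethyl-3-(prop-2-en-1-yl)cyclopentyl]ethan-1-one
Conditions: CH2=CHMgBr (4 equiv), CuI (2 equiv), THF, −40 to 0 °C; aq NH4Cl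
Reagents that add atoms: vinylmagnesium bromide, C=C[Mg]Br
Why: SN2 alkylation of a vinyl cuprate by a primary iodide forms C1''–C2'', the weakly basic cuprate should neither add to nor enolise the strongly hindered methyl ketone, and the neighbouring stereocentre is not involved (its descriptor changes only through CIP ranking).

Step 6
Reactants: 7 1-[(1S,3S)-1,2,2-trimethyl-3-(prop-2-en-1-yl)cyclopentyl]ethan-1-one
Product: 9 1-[(1S,3S)-1,2,2-trimethyl-3-(prop-2-en-1-yl)cyclopentyl]ethenyl trifluoromethanesulfonate, via potassium enolate 8 (not isolated)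
Conditions: KHMDS, THF, −78 °C; then PhNTf2, −78 to 0 °C
Reagents that add atoms: N-phenylbis(trifluoromethanesulfonimide), O=S(=O)(N(c1ccccc1)S(=O)(=O)C(F)(F)F)C(F)(F)F
Why: Enol triflate formation is regiochemically unambiguous because only the methyl group carries α-hydrogens, and O-triflation of the enolate installs the activating group for the latent vinyl cation.

Step 7
Reactants: 9 1-[(1S,3S)-1,2,2-trimethyl-3-(prop-2-en-1-yl)cyclopentyl]ethenyl trifluoromethanesulfonate; 10 2-methylidenepropane-1,3-diyl diacetate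
Product: 11 2-(2-{(1S,3S)-2,2,3-trimethyl-3-[1-(trifluoromethylsulfonyloxy)ethenyl]cyclopentyl}ethylidene)propane-1,3-diyl diacetate
Conditions: Hoveyda–Grubbs II (5 mol %), 10 (4 equiv), 1,4-benzoquinone (10 mol %), CH2Cl2, 40 °C
Reagents that add atoms: none
Why: Olefin cross metathesis of a terminal alkene with an excess of a symmetrical 1,1-disubstituted alkene builds C2''=C3'' without any E/Z issue, while the electron-poor, neopentylic enol triflate C=C is a spectator.

Step 8
Reactants: 11 2-(2-{(1S,3S)-2,2,3-trimethyl-3-[1-(trifluoromethylsulfonyloxy)ethenyl]cyclopentyl}ethylidene)propane-1,3-diyl diacetate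
Product: 14 ({(5S)-5-[4-acetoxy-3-(acetoxymethyl)but-2-en-1-yl]-2,6,6-trimethylcyclohex-1-en-1-yl}methyl)triphenylphosphonium trifluoromethanesulfonate, via vinyl cation triflate 12 (not isolated), via allyl cation triflate 13 (not isolated)
Conditions: PPh3 (3 equiv), (CF3)2CHOH (0.2 M), Ar, sealed tube, 90 °C; precipitation with Et2O
Reagents that add atoms: triphenylphosphine, c1ccc(cc1)P(c1ccccc1)c1ccccc1
Why: Proposed new method: heating in the strongly ionising, barely nucleophilic solvent should heterolyse the C6'–OTf bond to the linear α-(tert-alkyl)vinyl cation 12, whose empty in-plane p orbital can align by free rotation with the C5'–C1' σ bond; C1' then migrates from C5' to C6' (Wagner–Meerwein 1,2-shift), which inserts the exocyclic C6' into the cyclopentane and gives the 2-methylidenecyclohexyl (allyl) cation 13, trapped irreversibly by PPh3 at its primary terminus C7'. The closest known reaction types are the 1,2-methyl shift of α-tert-butylvinyl cations generated by solvolysis of the corresponding enol triflate or by HX addition to tert-butylacetylene, and the SN1 formation of allylic phosphonium salts from allyl cations (vinyl-β-ionol with PPh3·HX). No ring is closed by cyclisation: the six-membered ring arises from the five-membered one by one-carbon enlargement through a suprafacial 1,2-alkyl shift. No stereocentre is created; the quaternary centre C5' becomes trigonal, and C2', which never carries or adjoins charge, keeps the configuration of camphoric acid C3. The step needs (i) migration of C1' rather than C4' or CH3, secured because C1' is the only fully substituted and thus best charge-bearing migrating carbon and because its departure relieves the vicinal quaternary C5'/C1' congestion and the cyclopentane strain, (ii) capture at C7' rather than C5', secured by the bulk of PPh3, which thereby fixes the tetrasubstituted C5'=C6' bond, and (iii) an inert side-chain alkene, secured by its two electron-withdrawing acetoxymethyl groups. The overall change (enol triflate + PPh3 → phosphonium triflate) releases neither acid nor base, so the acetates should survive.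

**Unprimed half, from (+)-camphoric acid**

Step 9
Reactants: 15 (1R,3S)-(+)-camphoric acid
Product: 16 (1R,3S)-3-(methoxycarbonyl)-1,2,2-trimethylcyclopentane-1-carboxylic acid
Conditions: MeOH, H2SO4 (cat.), reflux
Reagents that add atoms: methanol, CO
Why: Fischer esterification is selective for the secondary carboxyl for the steric reason given in step 1 and leaves both stereocentres alone.

Step 10
Reactants: 16 (1R,3S)-3-(methoxycarbonyl)-1,2,2-trimethylcyclopentane-1-carboxylic acid
Product: 18 (1R,5S)-1,8,8-trimethyl-3-oxabicyclo[3.2.1]octan-2-one, via hydroxy acid 17 (not isolated)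
Conditions: LiBH4 (3 equiv), THF, 0 °C to reflux; then 2 M HCl, rt
Reagents that add atoms: none
Why: Chemoselective borohydride reduction of the ester beside the carboxylate and lactonisation of the cis-hydroxy acid proceed as in step 2.

Step 11
Reactants: 18 (1R,5S)-1,8,8-trimethyl-3-oxabicyclo[3.2.1]octan-2-one
Product: 19 1-[(1R,3S)-3-(hydroxymethyl)-1,2,2-trimethylcyclopentyl]ethan-1-one
Conditions: MeLi (1.05 equiv), Et2O, −78 to −20 °C; then H2O
Reagents that add atoms: methyllithium, [Li]C
Why: Single 1,2-addition of MeLi to the hindered, non-enolisable lactone delivers C7 and the free primary alcohol as in step 3.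

Step 12
Reactants: 19 1-[(1R,3S)-3-(hydroxymethyl)-1,2,2-trimethylcyclopentyl]ethan-1-one
Product: 20 1-[(1R,3S)-3-(iodomethyl)-1,2,2-trimethylcyclopentyl]ethan-1-one
Conditions: I2, PPh3, imidazole, CH2Cl2, 0 °C to rt
Reagents that add atoms: iodine, II
Why: Appel-type iodination of the only primary alcohol proceeds as in step 4.

Step 13
Reactants: 20 1-[(1R,3S)-3-(iodomethyl)-1,2,2-trimethylcyclopentyl]ethan-1-one
Product: 21 1-[(1R,3R)-1,2,2-trimethyl-3-(3-methylbut-2-en-1-yl)cyclopentyl]ethan-1-one
Conditions: Me2C=CHMgBr (4 equiv), CuI (2 equiv), THF, −40 °C to rt; aq NH4Cl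
Reagents that add atoms: 2-methylprop-1-enylmagnesium bromide, CC(C)=C[Mg]Br
Why: SN2 alkylation of an alkenyl cuprate by the primary iodide installs the whole prenyl group in one C1''–C2'' bond formation, with the hindered ketone and the adjacent stereocentre untouched.

Step 14
Reactants: 21 1-[(1R,3R)-1,2,2-trimethyl-3-(3-methylbut-2-en-1-yl)cyclopentyl]ethan-1-one
Product: 23 1-[(1R,3R)-1,2,2-trimethyl-3-(3-methylbut-2-en-1-yl)cyclopentyl]ethenyl trifluoromethanesulfonate, via potassium enolate 22 (not isolated)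
Conditions: KHMDS, THF, −78 °C; then PhNTf2, −78 to 0 °C
Reagents that add atoms: N-phenylbis(trifluoromethanesulfonimide), O=S(=O)(N(c1ccccc1)S(=O)(=O)C(F)(F)F)C(F)(F)F
Why: Enol triflate formation from the only possible enolate proceeds as in step 6.

Step 15
Reactants: 23 1-[(1R,3R)-1,2,2-trimethyl-3-(3-methylbut-2-en-1-yl)cyclopentyl]ethenyl trifluoromethanesulfonate
Product: 26 {[(5R)-2,6,6-trimethyl-5-(3-methylbut-2-en-1-yl)cyclohex-1-en-1-yl]methyl}triphenylphosphonium trifluoromethanesulfonate, via vinyl cation triflate 24 (not isolated), via allyl cation triflate 25 (not isolated)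
Conditions: PPh3 (5 equiv), 2,6-di-tert-butyl-4-methylpyridine (0.3 equiv), (CF3)2CHOH (0.2 M), Ar, sealed tube, 90 °C; precipitation with Et2O
Reagents that add atoms: triphenylphosphine, c1ccc(cc1)P(c1ccccc1)c1ccccc1
Why: Proposed new method: the same ionisation, 1,2-shift of C1 from C5 to C6 and phosphine capture at C7 as in step 8 (closest known types: methyl shift in α-tert-butylvinyl cations from enol triflate solvolysis, and SN1 formation of allylic phosphonium salts), here with a nucleophilic prenyl alkene on board, which should be outrun because the σ-shift needs no conformational change, because PPh3 is far more nucleophilic toward carbenium ions than a trisubstituted alkene that can reach C5, C6 or C7 only through a strained bridged bicycle, and because the buffered medium stays neutral; no stereocentre is formed and C2 is untouched.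

**Assembly**

Step 16
Reactants: 26 {[(5R)-2,6,6-trimethyl-5-(3-methylbut-2-en-1-yl)cyclohex-1-en-1-yl]methyl}triphenylphosphonium trifluoromethanesulfonate; 27 crocetindial (all-E-8,8'-diapocarotene-8,8'-dial)
Product: 29 (2R,all-E)-2-(3-methylbut-2-en-1-yl)-8'-apo-β-caroten-8'-al, via ylide 28 (not isolated)
Conditions: NaHMDS (1.0 equiv), THF, −78 to 0 °C; added to 27 (3 equiv), THF/CH2Cl2, 0 °C to rt; then heptane, reflux, dark (Z→E)
Reagents that add atoms: none
Why: Wittig olefination in the C10 + C20 + C10 manner used for carotenoids with hindered (di-ortho-substituted arylmethyl) ylides; excess dialdehyde favours mono-olefination, and the crowded 7Z isomer relaxes thermally to 7E.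

Step 17
Reactants: 14 ({(5S)-5-[4-acetoxy-3-(acetoxymethyl)but-2-en-1-yl]-2,6,6-trimethylcyclohex-1-en-1-yl}methyl)triphenylphosphonium trifluoromethanesulfonate; 29 (2R,all-E)-2-(3-methylbut-2-en-1-yl)-8'-apo-β-caroten-8'-al
Product: 31 (2R,2'S,all-E)-2'-[4-acetoxy-3-(acetoxymethyl)but-2-en-1-yl]-2-(3-methylbut-2-en-1-yl)-β,β-carotene, via ylide 30 (not isolated)
Conditions: NaHMDS (1.0 equiv), THF, −78 °C; then 29, −78 °C to rt; then heptane/EtOH, reflux, Ar, dark (Z→E), crystallisation
Reagents that add atoms: none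
Why: Second Wittig olefination; the P–CH2 protons are by far the most acidic in 14, so one equivalent of amide base should give the ylide without touching the acetates, and equilibration converges on the all-E polyene.

Step 18
Reactants: 31 (2R,2'S,all-E)-2'-[4-acetoxy-3-(acetoxymethyl)but-2-en-1-yl]-2-(3-methylbut-2-en-1-yl)-β,β-carotene
Product: 32 (2R,2'S,all-E)-2'-[4-hydroxy-3-(hydroxymethyl)but-2-en-1-yl]-2-(3-methylbut-2-en-1-yl)-β,β-carotene (target)
Conditions: K2CO3 (cat.), MeOH/THF, rt, Ar, dark
Reagents that add atoms: none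
Why: Base-catalysed transesterification (Zemplén-type methanolysis) removes both acetates under conditions routinely tolerated by carotenoid polyenes and affects no stereocentre.

**Compound list**

1 | (1S,3R)-(−)-camphoric acid | OC(=O)[C@@]1(C)CC[C@@H](C(=O)O)C1(C)C | starting material
2 | (1S,3R)-3-(methoxycarbonyl)-1,2,2-trimethylcyclopentane-1-carboxylic acid | OC(=O)[C@@]1(C)CC[C@@H](C(=O)OC)C1(C)C | intermediate
3 | (1S,3R)-3-(hydroxymethyl)-1,2,2-trimethylcyclopentane-1-carboxylic acid | OC(=O)[C@@]1(C)CC[C@@H](CO)C1(C)C | intermediate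
4 | (1S,5R)-1,8,8-trimethyl-3-oxabicyclo[3.2.1]octan-2-one | O=C1OC[C@@H]2CC[C@@]1(C)C2(C)C | intermediate
5 | 1-[(1S,3R)-3-(hydroxymethyl)-1,2,2-trimethylcyclopentyl]ethan-1-one | CC(=O)[C@@]1(C)CC[C@@H](CO)C1(C)C | intermediate
6 | 1-[(1S,3R)-3-(iodomethyl)-1,2,2-trimethylcyclopentyl]ethan-1-one | CC(=O)[C@@]1(C)CC[C@@H](CI)C1(C)C | intermediate
7 | 1-[(1S,3S)-1,2,2-trimethyl-3-(prop-2-en-1-yl)cyclopentyl]ethan-1-one | CC(=O)[C@@]1(C)CC[C@@H](CC=C)C1(C)C | intermediate
8 | potassium enolate of 7 | [K+].C=C([O-])[C@@]1(C)CC[C@@H](CC=C)C1(C)C | intermediate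
9 | 1-[(1S,3S)-1,2,2-trimethyl-3-(prop-2-en-1-yl)cyclopentyl]ethenyl trifluoromethanesulfonate | C=C(OS(=O)(=O)C(F)(F)F)[C@@]1(C)CC[C@@H](CC=C)C1(C)C | intermediate
10 | 2-methylidenepropane-1,3-diyl diacetate | C=C(COC(C)=O)COC(C)=O | starting material
11 | 2-(2-{(1S,3S)-2,2,3-trimethyl-3-[1-(trifluoromethylsulfonyloxy)ethenyl]cyclopentyl}ethylidene)propane-1,3-diyl diacetate | C=C(OS(=O)(=O)C(F)(F)F)[C@@]1(C)CC[C@@H](CC=C(COC(C)=O)COC(C)=O)C1(C)C | intermediate
12 | α-(cyclopentyl)vinyl cation triflate from 11 | C=[C+][C@@]1(C)CC[C@@H](CC=C(COC(C)=O)COC(C)=O)C1(C)C.[O-]S(=O)(=O)C(F)(F)F | intermediate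
13 | ring-enlarged 1-methyl-2-methylidenecyclohexyl (allyl) cation triflate | C=C1[C+](C)CC[C@@H](CC=C(COC(C)=O)COC(C)=O)C1(C)C.[O-]S(=O)(=O)C(F)(F)F | intermediate
14 | ({(5S)-5-[4-acetoxy-3-(acetoxymethyl)but-2-en-1-yl]-2,6,6-trimethylcyclohex-1-en-1-yl}methyl)triphenylphosphonium trifluoromethanesulfonate | C([P+](c1ccccc1)(c1ccccc1)c1ccccc1)C2=C(C)CC[C@@H](CC=C(COC(C)=O)COC(C)=O)C2(C)C.[O-]S(=O)(=O)C(F)(F)F | intermediate
15 | (1R,3S)-(+)-camphoric acid | OC(=O)[C@]1(C)CC[C@H](C(=O)O)C1(C)C | starting material
16 | (1R,3S)-3-(methoxycarbonyl)-1,2,2-trimethylcyclopentane-1-carboxylic acid | OC(=O)[C@]1(C)CC[C@H](C(=O)OC)C1(C)C | intermediate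
17 | (1R,3S)-3-(hydroxymethyl)-1,2,2-trimethylcyclopentane-1-carboxylic acid | OC(=O)[C@]1(C)CC[C@H](CO)C1(C)C | intermediate
18 | (1R,5S)-1,8,8-trimethyl-3-oxabicyclo[3.2.1]octan-2-one | O=C1OC[C@H]2CC[C@]1(C)C2(C)C | intermediate
19 | 1-[(1R,3S)-3-(hydroxymethyl)-1,2,2-trimethylcyclopentyl]ethan-1-one | CC(=O)[C@]1(C)CC[C@H](CO)C1(C)C | intermediate
20 | 1-[(1R,3S)-3-(iodomethyl)-1,2,2-trimethylcyclopentyl]ethan-1-one | CC(=O)[C@]1(C)CC[C@H](CI)C1(C)C | intermediate
21 | 1-[(1R,3R)-1,2,2-trimethyl-3-(3-methylbut-2-en-1-yl)cyclopentyl]ethan-1-one | CC(=O)[C@]1(C)CC[C@H](CC=C(C)C)C1(C)C | intermediate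
22 | potassium enolate of 21 | [K+].C=C([O-])[C@]1(C)CC[C@H](CC=C(C)C)C1(C)C | intermediate
23 | 1-[(1R,3R)-1,2,2-trimethyl-3-(3-methylbut-2-en-1-yl)cyclopentyl]ethenyl trifluoromethanesulfonate | C=C(OS(=O)(=O)C(F)(F)F)[C@]1(C)CC[C@H](CC=C(C)C)C1(C)C | intermediate
24 | α-(cyclopentyl)vinyl cation triflate from 23 | C=[C+][C@]1(C)CC[C@H](CC=C(C)C)C1(C)C.[O-]S(=O)(=O)C(F)(F)F | intermediate
25 | ring-enlarged allyl cation triflate (prenyl series) | C=C1[C+](C)CC[C@H](CC=C(C)C)C1(C)C.[O-]S(=O)(=O)C(F)(F)F | intermediate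
26 | {[(5R)-2,6,6-trimethyl-5-(3-methylbut-2-en-1-yl)cyclohex-1-en-1-yl]methyl}triphenylphosphonium trifluoromethanesulfonate | CC(C)=CC[C@H]1CCC(C)=C(C[P+](c2ccccc2)(c2ccccc2)c2ccccc2)C1(C)C.[O-]S(=O)(=O)C(F)(F)F | intermediate
27 | crocetindial (all-E-8,8'-diapocarotene-8,8'-dial) | O=C/C(C)=C/C=C/C(C)=C/C=C/C=C(C)/C=C/C=C(C)/C=O | starting material
28 | ylide from 26 | CC(C)=CC[C@H]1CCC(C)=C(C=P(c2ccccc2)(c2ccccc2)c2ccccc2)C1(C)C | intermediate
29 | (2R,all-E)-2-(3-methylbut-2-en-1-yl)-8'-apo-β-caroten-8'-al | CC(C)=CC[C@H]1CCC(C)=C(/C=C/C(C)=C/C=C/C(C)=C/C=C/C=C(C)/C=C/C=C(C)/C=O)C1(C)C | intermediate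
30 | ylide from 14 | C(=P(c1ccccc1)(c1ccccc1)c1ccccc1)C2=C(C)CC[C@@H](CC=C(COC(C)=O)COC(C)=O)C2(C)C | intermediate
31 | (2R,2'S,all-E)-2'-[4-acetoxy-3-(acetoxymethyl)but-2-en-1-yl]-2-(3-methylbut-2-en-1-yl)-β,β-carotene | CC(C)=CC[C@H]1CCC(C)=C(/C=C/C(C)=C/C=C/C(C)=C/C=C/C=C(C)/C=C/C=C(C)/C=C/C2=C(C)CC[C@@H](CC=C(COC(C)=O)COC(C)=O)C2(C)C)C1(C)C | intermediate
32 | (2R,2'S,all-E)-2'-[4-hydroxy-3-(hydroxymethyl)but-2-en-1-yl]-2-(3-methylbut-2-en-1-yl)-β,β-carotene | CC(C)=CC[C@H]1CCC(C)=C(/C=C/C(C)=C/C=C/C(C)=C/C=C/C=C(C)/C=C/C=C(C)/C=C/C2=C(C)CC[C@@H](CC=C(CO)CO)C2(C)C)C1(C)C | target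

**Step count**

Total step count: 18.

Longest linear sequence: 10 steps (steps 9–18 from (+)-camphoric acid). The branch from (−)-camphoric acid (steps 1–8, 17, 18) is equally long.

**Steps most likely to fail**

**1. Step 8.** After heterolysis the vinyl cation may lose a vinylic proton (alkyne formation). It may also be captured before the shift, or let C4' or the methyl group migrate instead of C1'. Ionisation may also be too slow at temperatures the allylic acetates tolerate in the presence of PPh3.

The fallback uses known chemistry. It sets out from ketone 7 and comes back at ylide 30 (and thus 31).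
- LiAlH4 reduction of 7 gives the secondary carbinol 1-[(1S,3S)-1,2,2-trimethyl-3-(prop-2-en-1-yl)cyclopentyl]ethan-1-ol F1.
- Acid-catalysed retropinacol (Wagner–Meerwein) dehydration (p-TsOH, toluene, reflux) enlarges the ring and equilibrates the olefins to (4S)-1,2,3,3-tetramethyl-4-(prop-2-en-1-yl)cyclohex-1-ene F2.
- Cross metathesis with 10 as in step 7 gives the tetramethylcyclohexenyl diacetate F3.
- A Schenck ene reaction with singlet oxygen (O2, tetraphenylporphyrin, hν, CH2Cl2, 0 °C) attacks the electron-rich tetrasubstituted alkene. It abstracts hydrogen from the methyl group geminal to the bulky C1' substituent and gives the tertiary allylic hydroperoxide F4.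
- PPh3 reduces F4 in the same flask to the tertiary allylic alcohol F5.
- PPh3·HBr (CH2Cl2/MeOH, rt) converts F5 with allylic transposition, as for vinyl-β-ionol, into the phosphonium bromide F6.
- Deprotonation of F6 under the conditions of step 17 gives 30.

**2. Step 15.** The nucleophilic trisubstituted side-chain alkene is held cis to the cationic carbon. It may take part in the ionisation or intercept the vinyl or allyl cation (cation–olefin cyclisation to bridged bicycles) before migration and phosphine capture. Adventitious acid may also protonate it.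

The fallback uses known chemistry. It sets out from iodide 20 and comes back at ylide 28 (and thus 29).
- The vinyl cuprate of step 5 gives the allyl ketone 1-[(1R,3R)-1,2,2-trimethyl-3-(prop-2-en-1-yl)cyclopentyl]ethan-1-one F7.
- LiAlH4 gives the secondary carbinol F8.
- p-TsOH in refluxing toluene effects the retropinacol ring enlargement to (4R)-1,2,3,3-tetramethyl-4-(prop-2-en-1-yl)cyclohex-1-ene F9.
- The Schenck ene reaction, to which the terminal alkene is inert, gives the tertiary allylic hydroperoxide F10, reduced by PPh3 to the tertiary allylic alcohol F11.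
- Only now is the prenyl group made, by cross metathesis in 2-methylbut-2-ene (Grubbs II). This gives the prenylated tertiary allylic alcohol F12.
- PPh3·HBr, which tolerates isolated trisubstituted alkenes as in acyclic C15 carotenoid salts, gives the phosphonium bromide F13.
- Deprotonation of F13 as in step 16 gives 28.

**3. Step 7.** Cross metathesis with the sluggish 1,1-disubstituted partner may stall. Homodimerisation of the allyl compound or ruthenium-hydride isomerisation of allyl to propenyl would then take over.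

The fallback replaces metathesis by carbonyl condensation. It sets out from 9 and comes back at 11.
- Lemieux–Johnson cleavage (OsO4 cat., NaIO4, 2,6-lutidine, dioxane/H2O) of the terminal alkene, with the electron-poor enol triflate left alone, gives the aldehyde F14.
- Knoevenagel condensation with dimethyl malonate (TiCl4, pyridine, THF, 0 °C) gives the alkylidene malonate F15.
- DIBAL-H (excess, CH2Cl2, −78 to 0 °C) reduces both esters to the 2-alkylidenepropane-1,3-diol F16.
- Ac2O/pyridine gives 11.

**Further compounds**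

F1 | step 8 | 1-[(1S,3S)-1,2,2-trimethyl-3-(prop-2-en-1-yl)cyclopentyl]ethan-1-ol (both carbinol epimers) | CC(O)[C@@]1(C)CC[C@@H](CC=C)C1(C)C
F2 | step 8 | (4S)-1,2,3,3-tetramethyl-4-(prop-2-en-1-yl)cyclohex-1-ene | CC1=C(C)CC[C@@H](CC=C)C1(C)C
F3 | step 8 | 2-{2-[(1S)-2,2,3,4-tetramethylcyclohex-3-en-1-yl]ethylidene}propane-1,3-diyl diacetate | CC1=C(C)CC[C@@H](CC=C(COC(C)=O)COC(C)=O)C1(C)C
F4 | step 8 | 2-{2-[(1S)-4-hydroperoxy-2,2,4-trimethyl-3-methylidenecyclohexyl]ethylidene}propane-1,3-diyl diacetate (C4 epimers) | C=C1C(C)(OO)CC[C@@H](CC=C(COC(C)=O)COC(C)=O)C1(C)C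
F5 | step 8 | 2-{2-[(1S)-4-hydroxy-2,2,4-trimethyl-3-methylidenecyclohexyl]ethylidene}propane-1,3-diyl diacetate (C4 epimers) | C=C1C(C)(O)CC[C@@H](CC=C(COC(C)=O)COC(C)=O)C1(C)C
F6 | step 8 | ({(5S)-5-[4-acetoxy-3-(acetoxymethyl)but-2-en-1-yl]-2,6,6-trimethylcyclohex-1-en-1-yl}methyl)triphenylphosphonium bromide | C([P+](c1ccccc1)(c1ccccc1)c1ccccc1)C2=C(C)CC[C@@H](CC=C(COC(C)=O)COC(C)=O)C2(C)C.[Br-]
F7 | step 15 | 1-[(1R,3R)-1,2,2-trimethyl-3-(prop-2-en-1-yl)cyclopentyl]ethan-1-one | CC(=O)[C@]1(C)CC[C@H](CC=C)C1(C)C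
F8 | step 15 | 1-[(1R,3R)-1,2,2-trimethyl-3-(prop-2-en-1-yl)cyclopentyl]ethan-1-ol (both carbinol epimers) | CC(O)[C@]1(C)CC[C@H](CC=C)C1(C)C
F9 | step 15 | (4R)-1,2,3,3-tetramethyl-4-(prop-2-en-1-yl)cyclohex-1-ene | CC1=C(C)CC[C@H](CC=C)C1(C)C
F10 | step 15 | (4R)-1-hydroperoxy-1,3,3-trimethyl-2-methylidene-4-(prop-2-en-1-yl)cyclohexane (C1 epimers) | C=C1C(C)(OO)CC[C@H](CC=C)C1(C)C
F11 | step 15 | (4R)-1,3,3-trimethyl-2-methylidene-4-(prop-2-en-1-yl)cyclohexan-1-ol (C1 epimers) | C=C1C(C)(O)CC[C@H](CC=C)C1(C)C
F12 | step 15 | (4R)-1,3,3-trimethyl-2-methylidene-4-(3-methylbut-2-en-1-yl)cyclohexan-1-ol (C1 epimers) | C=C1C(C)(O)CC[C@H](CC=C(C)C)C1(C)C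
F13 | step 15 | {[(5R)-2,6,6-trimethyl-5-(3-methylbut-2-en-1-yl)cyclohex-1-en-1-yl]methyl}triphenylphosphonium bromide | CC(C)=CC[C@H]1CCC(C)=C(C[P+](c2ccccc2)(c2ccccc2)c2ccccc2)C1(C)C.[Br-]
F14 | step 7 | 1-[(1S,3S)-1,2,2-trimethyl-3-(2-oxoethyl)cyclopentyl]ethenyl trifluoromethanesulfonate | C=C(OS(=O)(=O)C(F)(F)F)[C@@]1(C)CC[C@@H](CC=O)C1(C)C
F15 | step 7 | dimethyl 2-(2-{(1S,3S)-2,2,3-trimethyl-3-[1-(trifluoromethylsulfonyloxy)ethenyl]cyclopentyl}ethylidene)propanedioate | C=C(OS(=O)(=O)C(F)(F)F)[C@@]1(C)CC[C@@H](CC=C(C(=O)OC)C(=O)OC)C1(C)C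
F16 | step 7 | 1-{(1S,3S)-3-[4-hydroxy-3-(hydroxymethyl)but-2-en-1-yl]-1,2,2-trimethylcyclopentyl}ethenyl trifluoromethanesulfonate | C=C(OS(=O)(=O)C(F)(F)F)[C@@]1(C)CC[C@@H](CC=C(CO)CO)C1(C)C
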